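66.4% of target in the larch run at 60.0 min and 65.5% in the maple run at 40.0 min differ by 0.9 percentage points, where a reading carries 1 point, although the loadings are 0.34 mol% and 0.52 mol%. Loading multiplied by time is 0.204 min for the first and 0.208 min for the second. This product, taken at one charge concentration, is the catalyst clock, and for the flask at 1.0 h it stands at 0.414 min. Its zero of the scale is the symmetric case, in which flasks of one charge hold the same target at the same clock.

common to all: solid substrate 11 mM
- larch: free catalyst 0.34 mol%; run made earlier
- maple: free catalyst 0.52 mol%; run made earlier
- flask: free catalyst 0.69 mol%; time 1.0 h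

- larch (time / min: target / %, solid substrate / %): 10.0: 9.7, 20.9; 20.0: 23.5, 10.1; 30.0: 36.2, 0.1; 40.0: 48.4, 0.6; 50.0: 55.1, 0.2; 60.0: 66.4, 0.9; 80.0: 77.8, 1.1
- maple (time / min: target / %, solid substrate / %): 10.0: 18.2, 20.2; 20.0: 35.5, 0; 30.0: 51.8, 0.1; 40.0: 65.5, 1.2; 50.0: 76.0, 0; 60.0: 84.6, 0; 80.0: 92.4, 0.7

(standard deviation of a reading: 1 percentage point)

* amount of target in percent of the solid substrate charged, at 6.0 min, 20 min, 40 min and 1.0 h

In the first instants the solid substrate enters solution on ordinary time: at 10.0 min the solid reads 20.9% in the larch run and 20.2% in the maple run, while target reads 9.7% and 18.2%. In the middle, the part of the charge that is neither target nor solid reads 69.4% and then 66.4% in the larch run, so the solution holds near one level and target climbs almost straight, a pseudo-zero-order stretch. The solid then reads 0.1% in the larch run at 30.0 min, and from there the curve bends.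

The reckoning for the flask reads the runs at equal clock. At 40 min the flask stands at 0.276 min, beside the larch run at 80.0 min with 0.272 min, which gives 77.8%. At 1.0 h it stands beside the maple run at 80.0 min, which gives 92.4%. At 20 min, interpolation in the maple run gives 46.2%. At 6.0 min, interpolation between the first readings of the two runs gives 13.2%, which is taken as a ceiling because the flask has had less time to dissolve.

The forecast gives 10%, 45%, 79% and 92%, lower than this reckoning at the first point, having scaled time by catalyst “with a small early lag from dissolution”.

The flask gives 11.4%, 45.5%, 77.8% and 92.0%.

    catalyst intermediate B ⇌ free catalyst + target (K = 0.0750 M, k = 39.2 /min)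
    solid substrate ⇌ starting material, rate k2*(cs2 - [starting material]) while solid is left; crystals form when [starting material] > cs2 (solubility = 7.60 mM, k = 0.479 /min)
    starting material + free catalyst ⇌ catalyst intermediate A (K = 123 /M, k = 1930 /M/min)
    catalyst intermediate A → catalyst intermediate B (k = 12.6 /min)

At clock 0.414 min the flask holds 92.0% of target, beside 92.4% in the maple run at 0.416 min, and at that time catalyst intermediate B relaxes with free catalyst + target, both ways together, with a half-life of 0.0156 min, short against 1.0 h, while 12.7% of the catalyst stands as catalyst intermediate B. A neighbouring flask at twice the dilution, with the same loading and so the same clock 0.414 min, holds 77.4% of target, 15 points below the flask.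

The numbers in the tables were computed for an exercise.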